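## Retrosynthetic overview

1. The strategy rests on ring C. C4a carries the acyl carbon C4 and the neighbouring C8a carries O1, so ring C is an ortho-acyl aryl ether. It is cut at C4–C4a, O1–C8a and O1–C2 into a 3-bromoaryne (ring A, from silyl triflate 6) and the 2-arylacrylic acid 17 (ring B plus C2, C3, C4).
2. The bromine at C5 only steers the aryne addition and is removed afterwards. The single stereocentre C3 is set late: racemic ketone 21 → cis-(3S,4S) alcohol 22 by transfer-hydrogenative dynamic kinetic resolution → reoxidation → acidic unmasking.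
3. Triflate 6 comes from hydroquinone (mono-MOM ether, ortho-dibromination, retro-Brook silyl shift, triflation). Acid 17 comes from pyrogallol (diphenylmethylene ketal, prenyl ether Claisen rearrangement for the 1,1-dimethylallyl group, O-methylation, ortho-lithiation/borylation, Suzuki coupling with ethyl 2-bromoacrylate, saponification).
4. Ring order: rings A and B are bought as benzenes, the benzodioxole of step 5 is only a protecting ring, and ring C is the one ring formed (step 12).

Key step: step 12

Remark 1: "Ar" stands throughout for the protected ring B unit 7-methoxy-6-(2-methylbut-3-en-2-yl)-2,2-diphenyl-1,3-benzodioxol-4-yl.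

Remark 2 (assumption): the target is 3S. RuCl[(S,S)-TsDPEN](p-cymene) is assumed to show the sense of induction usual for aryl ketones (S carbinol); if the opposite sense were found, the (R,R) ligand would be used and nothing else changes.

## Route

Step 1
Reactants: 1 hydroquinone
Product: 2 4-(methoxymethoxy)phenol
Conditions: NaH (1.0 equiv), MOMCl (1.0 equiv), hydroquinone (3 equiv), THF/DMF, 0 °C to rt
Reagents that add atoms: chloromethyl methyl ether, COCCl
Why: Williamson-type O-alkylation of the monophenoxide, where the excess of hydroquinone over base and MOMCl should hold the reaction at the mono-ether and unreacted hydroquinone is removed by aqueous extraction.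

Step 2
Reactants: 2 4-(methoxymethoxy)phenol
Product: 3 2,6-dibromo-4-(methoxymethoxy)phenol
Conditions: NBS (2.05 equiv), i-Pr2NH (cat.), dry CH2Cl2, 0 °C to rt
Reagents that add atoms: N-bromosuccinimide, O=C1CCC(=O)N1Br
Why: Amine-catalysed electrophilic aromatic bromination with NBS goes to both positions ortho to the free hydroxyl (para is blocked) under non-acidic conditions that the MOM acetal tolerates.

Step 3
Reactants: 3 2,6-dibromo-4-(methoxymethoxy)phenol
Product: 4 [2,6-dibromo-4-(methoxymethoxy)phenoxy]trimethylsilane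
Conditions: (Me3Si)2NH, THF, 70 °C; evaporate
Reagents that add atoms: hexamethyldisilazane, C[Si](C)(C)N[Si](C)(C)C
Why: O-silylation of the phenol with HMDS, driven by loss of ammonia, prepares the silyl shift of the next step.

Step 4
Reactants: 4 [2,6-dibromo-4-(methoxymethoxy)phenoxy]trimethylsilane
Product: 6 2-bromo-4-(methoxymethoxy)-6-(trimethylsilyl)phenyl trifluoromethanesulfonate, via lithium silylphenoxide 5 (not isolated)
Conditions: n-BuLi (1.05 equiv), THF, −78 °C; then Tf2O, −78 °C
Reagents that add atoms: trifluoromethanesulfonic anhydride, O=S(=O)(OS(=O)(=O)C(F)(F)F)C(F)(F)F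
Why: Bromine–lithium exchange followed by retro-Brook 1,3 O→C silyl migration gives the ortho-silyl phenoxide, which Tf2O sulfonylates on oxygen, the standard entry to ortho-silylaryl triflates from ortho-bromophenols.

Step 5
Reactants: 7 pyrogallol
Product: 8 2,2-diphenyl-1,3-benzodioxol-4-ol
Conditions: Ph2CCl2 (1.1 equiv), neat, 170 °C, N2 sweep
Reagents that add atoms: dichlorodiphenylmethane, ClC(Cl)(c1ccccc1)c1ccccc1
Why: Thermal ketalisation of two adjacent hydroxyls with loss of HCl gives the five-membered diphenylmethylene ketal and necessarily leaves one terminal hydroxyl free.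

Step 6
Reactants: 8 2,2-diphenyl-1,3-benzodioxol-4-ol; 9 prenyl bromide (1-bromo-3-methylbut-2-ene)
Product: 10 4-[(3-methylbut-2-en-1-yl)oxy]-2,2-diphenyl-1,3-benzodioxole
Conditions: K2CO3, acetone, reflux
Reagents that add atoms: none
Why: Williamson ether synthesis, in which the phenoxide attacks the primary allylic carbon by SN2 and acetone favours O- over C-alkylation.

Step 7
Reactants: 10 4-[(3-methylbut-2-en-1-yl)oxy]-2,2-diphenyl-1,3-benzodioxole
Product: 11 5-(2-methylbut-3-en-2-yl)-2,2-diphenyl-1,3-benzodioxol-4-ol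
Conditions: PhNEt2, 190 °C, sealed tube, N2
Reagents that add atoms: none
Why: Aromatic Claisen rearrangement ([3,3]) transfers the allyl unit with allylic inversion to C5, the only free ortho position, which gives the 1,1-dimethylallyl group, while the basic amine solvent suppresses acid-induced cyclisation of the product phenol onto the alkene.

Step 8
Reactants: 11 5-(2-methylbut-3-en-2-yl)-2,2-diphenyl-1,3-benzodioxol-4-ol
Product: 12 4-methoxy-5-(2-methylbut-3-en-2-yl)-2,2-diphenyl-1,3-benzodioxole
Conditions: MeI, K2CO3, DMF, 40 °C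
Reagents that add atoms: iodomethane, CI
Why: Williamson O-methylation of the hindered phenoxide with a small, reactive electrophile.

Step 9
Reactants: 12 4-methoxy-5-(2-methylbut-3-en-2-yl)-2,2-diphenyl-1,3-benzodioxole
Product: 14 2-Ar-4,4,5,5-tetramethyl-1,3,2-dioxaborolane, via aryllithium 13 (not isolated)
Conditions: s-BuLi, TMEDA, THF, −78 to −40 °C; then i-PrOBpin, −78 °C to rt; aq. NH4Cl
Reagents that add atoms: 2-isopropoxy-4,4,5,5-tetramethyl-1,3,2-dioxaborolane, CC(C)OB1OC(C)(C)C(C)(C)O1
Why: Directed ortho-metalation, in which ring oxygen O1 of the benzodioxole directs lithiation to C7–H (the only ring C–H ortho to an oxygen) and the aryllithium is trapped by the borate ester.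

Step 10
Reactants: 14 2-Ar-4,4,5,5-tetramethyl-1,3,2-dioxaborolane; 15 ethyl 2-bromoacrylate
Product: 16 ethyl 2-Ar-prop-2-enoate
Conditions: PdCl2(dppf) (5 mol%), K2CO3, THF/H2O (10:1), BHT (cat.), 60 °C
Reagents that add atoms: none
Why: Suzuki–Miyaura coupling of the aryl boronate with the vinylic bromide installs the 1-(ethoxycarbonyl)vinyl unit intact, and mild base, moderate temperature and a radical inhibitor limit polymerisation of the acrylate.

Step 11
Reactants: 16 ethyl 2-Ar-prop-2-enoate
Product: 17 2-Ar-prop-2-enoic acid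
Conditions: LiOH, THF/H2O, 0 °C to rt; then 1 M HCl to pH 3 at 0 °C
Reagents that add atoms: lithium hydroxide, [Li+].[OH-]
Why: Ester saponification by acyl substitution, run without alcohol co-solvent to avoid alkoxide conjugate addition, with the ketal stable to base and to brief cold acidification.

Step 12
Reactants: 17 2-Ar-prop-2-enoic acid; 6 2-bromo-4-(methoxymethoxy)-6-(trimethylsilyl)phenyl trifluoromethanesulfonate
Product: 20 rac-5-bromo-7-(methoxymethoxy)-3-Ar-2,3-dihydro-4H-chromen-4-one, via bromoaryne 18 (not isolated), via cesium acylphenoxide 19 (not isolated)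
Conditions: 6 (1.5 equiv), CsF (4 equiv), BHT (cat.), THF, 110 °C, sealed tube
Reagents that add atoms: none
Why: CsF deprotonates 17 and desilylates 6, whose loss of triflate gives aryne 18; the carboxylate oxygen adds to the aryne carbon meta to bromine, the ortho aryl anion attacks the ester carbonyl through a four-membered alkoxide, and its opening moves the acyl group to carbon (formal aryne insertion into the acyl C–O bond) to give phenoxide 19. The closest known reaction type is the fluoride-induced C–O insertion of arynes into carboxylic acids to ortho-hydroxyaryl ketones, which with acrylic acids continues by oxa-Michael addition to 4-chromanones. Ring C closes by 6-endo-trig conjugate addition of the phenoxide oxygen to the CH2 terminus of the α-aryl enone (O1–C2). C3 arises by protonation of the enolate without facial control, so 20 is racemic by design and is resolved dynamically in step 14. The step needs regioselective addition to the aryne: bromine polarises and distorts the triple bond so that attack occurs at the distal carbon (future C8a) and the anion develops next to bromine (future C4a), which places the MOM ether at C7. It also needs acyl transfer to outrun protonation of the aryl anion, which the aprotic medium and the nearness of the carbonyl in the Z-ester conformation should secure.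

Step 13
Reactants: 20 rac-5-bromo-7-(methoxymethoxy)-3-Ar-2,3-dihydro-4H-chromen-4-one
Product: 21 rac-7-(methoxymethoxy)-3-Ar-2,3-dihydro-4H-chromen-4-one
Conditions: Pd(PPh3)4 (5 mol%), HCO2Na (3 equiv), DMF, 90 °C
Reagents that add atoms: none
Why: Palladium-catalysed hydrodehalogenation (oxidative addition of the aryl C–Br bond to zerovalent palladium, formate exchange, decarboxylation to the aryl palladium hydride, reductive elimination), which an isolated monosubstituted alkene without allylic hydrogens should survive.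

Step 14
Reactants: 21 rac-7-(methoxymethoxy)-3-Ar-2,3-dihydro-4H-chromen-4-one
Product: 22 (3S,4S)-7-(methoxymethoxy)-3-Ar-3,4-dihydro-2H-chromen-4-ol (cis)
Conditions: RuCl[(S,S)-TsDPEN](p-cymene) (2 mol%), HCO2H/Et3N, EtOAc, 40 °C
Reagents that add atoms: none
Why: Noyori-type asymmetric transfer hydrogenation with dynamic kinetic resolution, in which Et3N racemises C3 through the enol while the (S,S) catalyst delivers hydride to one carbonyl face (C4 becomes S) and only anti to the C3 aryl group, so the (3S)-ketone is consumed selectively and the cis-(3S,4S) alcohol should result.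

Step 15
Reactants: 22 (3S,4S)-7-(methoxymethoxy)-3-Ar-3,4-dihydro-2H-chromen-4-ol
Product: 23 (3S)-7-(methoxymethoxy)-3-Ar-2,3-dihydro-4H-chromen-4-one
Conditions: Dess–Martin periodinane, CH2Cl2, 0 °C to rt
Reagents that add atoms: none
Why: Dess–Martin oxidation of the benzylic alcohol under base-free conditions returns the ketone without enolisation at C3, so the S configuration set in step 14 is carried over.

Step 16
Reactants: 23 (3S)-7-(methoxymethoxy)-3-Ar-2,3-dihydro-4H-chromen-4-one
Product: 24 (3S)-3-[2,3-dihydroxy-4-methoxy-5-(2-methylbut-3-en-2-yl)phenyl]-7-hydroxy-2,3-dihydro-4H-chromen-4-one (CNP0134633.1)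
Conditions: 3 M aq. HCl, MeOH/THF, 40 °C
Reagents that add atoms: none
Why: Acid-catalysed acetal cleavage (transacetalisation of the MOM ether, hydrolysis of the diphenylmethylene ketal) in a base-free medium at moderate temperature to limit enolisation at C3, with no phenol ortho to the 1,1-dimethylallyl group that could cyclise onto it.

## Compound list

1 | hydroquinone | Oc1ccc(O)cc1 | starting material
2 | 4-(methoxymethoxy)phenol | COCOc1ccc(O)cc1 | intermediate
3 | 2,6-dibromo-4-(methoxymethoxy)phenol | COCOc1cc(Br)c(O)c(Br)c1 | intermediate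
4 | [2,6-dibromo-4-(methoxymethoxy)phenoxy]trimethylsilane | COCOc1cc(Br)c(O[Si](C)(C)C)c(Br)c1 | intermediate
5 | lithium 2-bromo-4-(methoxymethoxy)-6-(trimethylsilyl)phenoxide | COCOc1cc(Br)c([O-])c([Si](C)(C)C)c1.[Li+] | intermediate (not isolated)
6 | 2-bromo-4-(methoxymethoxy)-6-(trimethylsilyl)phenyl trifluoromethanesulfonate | COCOc1cc(Br)c(OS(=O)(=O)C(F)(F)F)c([Si](C)(C)C)c1 | intermediate
7 | pyrogallol | Oc1cccc(O)c1O | starting material
8 | 2,2-diphenyl-1,3-benzodioxol-4-ol | Oc1cccc2OC(c3ccccc3)(c3ccccc3)Oc12 | intermediate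
9 | prenyl bromide | CC(C)=CCBr | starting material
10 | 4-[(3-methylbut-2-en-1-yl)oxy]-2,2-diphenyl-1,3-benzodioxole | CC(C)=CCOc1cccc2OC(c3ccccc3)(c3ccccc3)Oc12 | intermediate
11 | 5-(2-methylbut-3-en-2-yl)-2,2-diphenyl-1,3-benzodioxol-4-ol | C=CC(C)(C)c1ccc2OC(c3ccccc3)(c3ccccc3)Oc2c1O | intermediate
12 | 4-methoxy-5-(2-methylbut-3-en-2-yl)-2,2-diphenyl-1,3-benzodioxole | C=CC(C)(C)c1ccc2OC(c3ccccc3)(c3ccccc3)Oc2c1OC | intermediate
13 | [7-methoxy-6-(2-methylbut-3-en-2-yl)-2,2-diphenyl-1,3-benzodioxol-4-yl]lithium | C=CC(C)(C)c1cc([Li])c2OC(c3ccccc3)(c3ccccc3)Oc2c1OC | intermediate (not isolated)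
14 | 2-[7-methoxy-6-(2-methylbut-3-en-2-yl)-2,2-diphenyl-1,3-benzodioxol-4-yl]-4,4,5,5-tetramethyl-1,3,2-dioxaborolane | C=CC(C)(C)c1cc(B2OC(C)(C)C(C)(C)O2)c3OC(c4ccccc4)(c4ccccc4)Oc3c1OC | intermediate
15 | ethyl 2-bromoacrylate | C=C(Br)C(=O)OCC | starting material
16 | ethyl 2-[7-methoxy-6-(2-methylbut-3-en-2-yl)-2,2-diphenyl-1,3-benzodioxol-4-yl]prop-2-enoate | C=C(C(=O)OCC)c1cc(C(C)(C)C=C)c(OC)c2OC(c3ccccc3)(c3ccccc3)Oc12 | intermediate
17 | 2-[7-methoxy-6-(2-methylbut-3-en-2-yl)-2,2-diphenyl-1,3-benzodioxol-4-yl]prop-2-enoic acid | C=C(C(=O)O)c1cc(C(C)(C)C=C)c(OC)c2OC(c3ccccc3)(c3ccccc3)Oc12 | intermediate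
18 | 3-bromo-5-(methoxymethoxy)benzyne | COCOC1=CC#CC(Br)=C1 | intermediate (not isolated)
19 | cesium 3-bromo-5-(methoxymethoxy)-2-(2-Ar-prop-2-enoyl)phenoxide | C=C(C(=O)c1c([O-])cc(OCOC)cc1Br)c1cc(C(C)(C)C=C)c(OC)c2OC(c3ccccc3)(c3ccccc3)Oc12.[Cs+] | intermediate (not isolated)
20 | rac-5-bromo-7-(methoxymethoxy)-3-Ar-2,3-dihydro-4H-chromen-4-one | C=CC(C)(C)c1cc(C2COc3cc(OCOC)cc(Br)c3C2=O)c4OC(c5ccccc5)(c5ccccc5)Oc4c1OC | intermediate
21 | rac-7-(methoxymethoxy)-3-Ar-2,3-dihydro-4H-chromen-4-one | C=CC(C)(C)c1cc(C2COc3cc(OCOC)ccc3C2=O)c4OC(c5ccccc5)(c5ccccc5)Oc4c1OC | intermediate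
22 | (3S,4S)-7-(methoxymethoxy)-3-Ar-3,4-dihydro-2H-chromen-4-ol (cis) | C=CC(C)(C)c1cc([C@H]2COc3cc(OCOC)ccc3[C@H]2O)c4OC(c5ccccc5)(c5ccccc5)Oc4c1OC | intermediate
23 | (3S)-7-(methoxymethoxy)-3-Ar-2,3-dihydro-4H-chromen-4-one | C=CC(C)(C)c1cc([C@H]2COc3cc(OCOC)ccc3C2=O)c4OC(c5ccccc5)(c5ccccc5)Oc4c1OC | intermediate
24 | (3S)-3-[2,3-dihydroxy-4-methoxy-5-(2-methylbut-3-en-2-yl)phenyl]-7-hydroxy-2,3-dihydro-4H-chromen-4-one | C=CC(C)(C)c1cc([C@H]2COc3cc(O)ccc3C2=O)c(O)c(O)c1OC | target

## Step count

Total: 16 steps. Longest linear sequence: 12 steps (steps 5–16, from pyrogallol). The ring A branch (steps 1–4) joins at step 12.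

## Steps most likely to fail

**1. Step 12 (aryne insertion and ring closure).** Three processes could override the acyl transfer:
- protonation of the ortho aryl anion before it attacks the carbonyl, which stops at the aryl ester;
- loss of bromide from the 2-bromoaryl anion to give a second aryne;
- thermal polymerisation of the 2-arylacrylic acid.

Fallback: ring C is brought in as a chromone; the fallback sets out from boronate 14 and comes back at 21.
- Commercial 1-(2,4-dihydroxyphenyl)ethanone F1 would be treated with MOMCl/K2CO3 in acetone (the chelated 2-hydroxyl stays free) to give 1-[2-hydroxy-4-(methoxymethoxy)phenyl]ethanone F2.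
- Condensation with DMF dimethyl acetal would give (E)-3-(dimethylamino)-1-[2-hydroxy-4-(methoxymethoxy)phenyl]prop-2-en-1-one F3.
- Cyclisation with I2/pyridine in CHCl3 would give 3-iodo-7-(methoxymethoxy)-4H-chromen-4-one F4.
- Suzuki–Miyaura coupling of F4 with 14 (PdCl2(dppf), K2CO3, dioxane/H2O) would give 7-(methoxymethoxy)-3-Ar-4H-chromen-4-one F5.
- Conjugate reduction with LiBH(s-Bu)3 in THF at −78 °C would give 21, which enters step 14; steps 10–13 are then not needed.

**2. Step 7 (Claisen rearrangement).** The ortho-dienone may undergo a second [3,3] shift to C7 (para to the oxygen) and end as the normal prenyl isomer, or the product phenol may add across its own alkene.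

Fallback: the quaternary carbon is built by enolate arylation; the fallback sets out from 8 and comes back at 12.
- Ortho-bromination of 8 (NBS, cat. i-Pr2NH, CH2Cl2) would give 5-bromo-2,2-diphenyl-1,3-benzodioxol-4-ol F6.
- Methylation (MeI, K2CO3, DMF) would give 5-bromo-4-methoxy-2,2-diphenyl-1,3-benzodioxole F7.
- Palladium-catalysed α-arylation of the lithium enolate of methyl 2-methylpropanoate (Pd(dba)2, P(t-Bu)3, toluene, rt) would give methyl 2-(4-methoxy-2,2-diphenyl-1,3-benzodioxol-5-yl)-2-methylpropanoate F8.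
- Reduction with i-Bu2AlH in CH2Cl2 at −78 °C would give 2-(4-methoxy-2,2-diphenyl-1,3-benzodioxol-5-yl)-2-methylpropanal F9.
- Wittig methylenation (Ph3P=CH2, THF) would give 12.

**3. Step 16 (final unmasking).** Acid-catalysed enolisation at C3 during the slower ketal hydrolysis could erode the enantiomeric purity, and prolonged acid could protonate the alkene.

Fallback: the acid-labile groups are exchanged for silyl ethers before the stereocentre is set; the fallback sets out from 21 and comes back at 24.
- Racemic 21 would be unmasked with HCl/MeOH (racemisation is irrelevant at this stage) to rac-3-[2,3-dihydroxy-4-methoxy-5-(2-methylbut-3-en-2-yl)phenyl]-7-hydroxy-2,3-dihydro-4H-chromen-4-one F10.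
- Silylation (TBSCl, imidazole, DMF) would give its tris(tert-butyldimethylsilyl) ether F11.
- Reduction under the conditions of step 14 would give the cis-(3S,4S) alcohol F12.
- Oxidation under the conditions of step 15 would give the (3S)-ketone F13.
- Desilylation with HF·pyridine in THF/pyridine at 0 °C, a non-basic and only weakly acidic medium, would give 24.

## Further compounds

F1 | step 12 | 1-(2,4-dihydroxyphenyl)ethanone (purchased) | CC(=O)c1ccc(O)cc1O
F2 | step 12 | 1-[2-hydroxy-4-(methoxymethoxy)phenyl]ethanone | CC(=O)c1ccc(OCOC)cc1O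
F3 | step 12 | (E)-3-(dimethylamino)-1-[2-hydroxy-4-(methoxymethoxy)phenyl]prop-2-en-1-one | CN(C)/C=C/C(=O)c1ccc(OCOC)cc1O
F4 | step 12 | 3-iodo-7-(methoxymethoxy)-4H-chromen-4-one | COCOc1ccc2c(c1)occ(I)c2=O
F5 | step 12 | 7-(methoxymethoxy)-3-[7-methoxy-6-(2-methylbut-3-en-2-yl)-2,2-diphenyl-1,3-benzodioxol-4-yl]-4H-chromen-4-one | C=CC(C)(C)c1cc(-c2coc3cc(OCOC)ccc3c2=O)c4OC(c5ccccc5)(c5ccccc5)Oc4c1OC
F6 | step 7 | 5-bromo-2,2-diphenyl-1,3-benzodioxol-4-ol | Oc1c(Br)ccc2OC(c3ccccc3)(c3ccccc3)Oc12
F7 | step 7 | 5-bromo-4-methoxy-2,2-diphenyl-1,3-benzodioxole | COc1c(Br)ccc2OC(c3ccccc3)(c3ccccc3)Oc12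
F8 | step 7 | methyl 2-(4-methoxy-2,2-diphenyl-1,3-benzodioxol-5-yl)-2-methylpropanoate | COC(=O)C(C)(C)c1ccc2OC(c3ccccc3)(c3ccccc3)Oc2c1OC
F9 | step 7 | 2-(4-methoxy-2,2-diphenyl-1,3-benzodioxol-5-yl)-2-methylpropanal | O=CC(C)(C)c1ccc2OC(c3ccccc3)(c3ccccc3)Oc2c1OC
F10 | step 16 | rac-3-[2,3-dihydroxy-4-methoxy-5-(2-methylbut-3-en-2-yl)phenyl]-7-hydroxy-2,3-dihydro-4H-chromen-4-one | C=CC(C)(C)c1cc(C2COc3cc(O)ccc3C2=O)c(O)c(O)c1OC
F11 | step 16 | rac-7-(tert-butyldimethylsilyloxy)-3-[2,3-bis(tert-butyldimethylsilyloxy)-4-methoxy-5-(2-methylbut-3-en-2-yl)phenyl]-2,3-dihydro-4H-chromen-4-one | C=CC(C)(C)c1cc(C2COc3cc(O[Si](C)(C)C(C)(C)C)ccc3C2=O)c(O[Si](C)(C)C(C)(C)C)c(O[Si](C)(C)C(C)(C)C)c1OC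
F12 | step 16 | (3S,4S)-7-(tert-butyldimethylsilyloxy)-3-[2,3-bis(tert-butyldimethylsilyloxy)-4-methoxy-5-(2-methylbut-3-en-2-yl)phenyl]-3,4-dihydro-2H-chromen-4-ol (cis) | C=CC(C)(C)c1cc([C@H]2COc3cc(O[Si](C)(C)C(C)(C)C)ccc3[C@H]2O)c(O[Si](C)(C)C(C)(C)C)c(O[Si](C)(C)C(C)(C)C)c1OC
F13 | step 16 | (3S)-7-(tert-butyldimethylsilyloxy)-3-[2,3-bis(tert-butyldimethylsilyloxy)-4-methoxy-5-(2-methylbut-3-en-2-yl)phenyl]-2,3-dihydro-4H-chromen-4-one | C=CC(C)(C)c1cc([C@H]2COc3cc(O[Si](C)(C)C(C)(C)C)ccc3C2=O)c(O[Si](C)(C)C(C)(C)C)c(O[Si](C)(C)C(C)(C)C)c1OC
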